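Lay a ruler through the south readings, from the second to the last.

- south: starting material 0.11 M (fed, over 15 s); solid reagent 0.70 equiv; initiator 1 mol%; run made earlier
- flask: starting material 0.22 M (fed, over 15 s); solid reagent 0.700 equiv; initiator 1 mol%; time 12 min

- south (time / min: starting material / %, target / %): 0.333: 99.6, 0.1; 0.833: 96.4, 3.1; 1.50: 93.1, 6.5; 2.50: 87.0, 12.0

(standard deviation of a reading: 0.5 percentage points)

- given per volume of solution although it is solid: solid reagent
- at the start none of the solid reagent is in solution
- the earlier runs do not show how much of partner is bound; that part of a forecast is a guess
- no earlier run changes the charge of initiator; that part of a forecast is a guess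

1. part of the starting material that has reacted at 12 min
2. share of free partner in free partner and idle adduct together, at 12 min

The slope of that ruler is the mean loss rate s, the part of the charged starting material lost per minute on the straight stretch: 0.0564 min⁻¹. I carry s unchanged to the flask, although its charge of starting material is twice that of the south run. Supposing the flask's rate never exceeds s, holding s for 12 min gives a bound from above of 67.7%, just under the 0.700 equiv of solid reagent, the limiting reagent of the charge if each target takes one partner. A bound from below comes from supposing that the flask stops where the south run was last read, at 13.0%.

To tighten the bracket, replace the curve by its mean. If the rate falls evenly from s to nothing over the 12 min, its mean is half of s, and my conversion is 33.8%. The south readings end at 2.50 min, so that fall is my assumption, and the error of this mean can reach either bound. The free share of partner stays a guess.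

The forecast says 47% and 45%, reasoning that “If rate scales with loading, percent per minute stays similar”. Its conversion lies inside the bracket, above mine.

The flask gives a free share of 58.3% and 23.2% reacted, a conversion inside the bracket and 11 percentage points below my mean.

    solid reagent ⇌ partner, rate k1*(cs1 - [partner]) while solid is left; crystals form when [partner] > cs1 (solubility = 0.100 M, k = 0.00483 s⁻¹)
    partner + first chain carrier → target + second chain carrier (k = 73700 M⁻¹ s⁻¹)
    starting material + initiating radical → capped initiator + first chain carrier (k = 3.25 × 10⁶ M⁻¹ s⁻¹)
    2 second chain carrier → ended chains A (k = 8.90 × 10⁷ M⁻¹ s⁻¹)
    starting material + second chain carrier → released group + first chain carrier (k = 1.35 × 10⁶ M⁻¹ s⁻¹)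
    first chain carrier → ended carrier (k = 81.5 s⁻¹)
    initiator → 2 initiating radical (k = 0.00868 s⁻¹)
    partner + released group ⇌ idle adduct, settled at all times (K = 360 M⁻¹)
    2 first chain carrier → ended chains B (k = 5.50 × 10⁸ M⁻¹ s⁻¹)

At 12 min the flask holds 77% of its starting material but 0.19% of its initiator, less of its own charge. Divided by s, the flask's conversion equals 4.11 min of straight-line running. The neighbour at 0.55 M, with the same equivalents and loadings, reaches 14.4%, which is 2.55 min at s.

The earlier runs and the new flask come from a simulation with constants of no real substance; the scatter is artificial.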